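The target is cut at C11=C12 into an ε-ring C25 phosphonium salt and a C15 epoxy dienal, which traces back to 5,6-epoxy-β-cyclogeranate. There, C5 and C6 are adjacent fully substituted carbons shared by ring A and the oxirane, so a single Darzens event, C5–C6 aldol bond followed by C6–O closure, builds both rings and both stereocentres at once. Its precursor is an open-chain 2-chloro-3,3-dimethyl-7-oxooctanoate, carried as the (–)-8-phenylmenthyl ester: the bulky chiral ester blocks Dieckmann acylation, shields one face of the chloro-enolate and leaves separable diastereomers; the auxiliary is released in the reduction that follows.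

Key step: step 5

Remark: positions are given in carotenoid numbering (ring A = C1–C6, C1 the gem-dimethyl carbon, C5 the methyl-bearing oxirane carbon, C6 the chain-bearing oxirane carbon; primed numbers belong to the ε half).
Assumption: (–)-8-phenylmenthol is taken as the auxiliary enantiomer that shields the enolate face leading to (5R,6S); the sense depends on the enolate geometry, and should the first run show the opposite sense, (+)-8-phenylmenthol is used in step 1 with nothing else changed.
Assumption: (R)-(+)-α-ionone is treated as a purchasable single enantiomer; its C6′ centre is carried unchanged into the target.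

Step 1
Reactants: 1 (–)-8-phenylmenthol, (1R,2S,5R)-5-methyl-2-(2-phenylpropan-2-yl)cyclohexan-1-ol; 2 3-methylbut-2-enoyl chloride
Product: 3 (1R,2S,5R)-5-methyl-2-(2-phenylpropan-2-yl)cyclohexyl 3-methylbut-2-enoate
Conditions: pyridine, 4-(dimethylamino)pyridine (cat.), CH2Cl2, 0 °C → rt
Reagents that add atoms: none
Why: Acylation of a secondary alcohol by an acid chloride under nucleophilic catalysis (esterification), run with pyridine as the only base so that the enoate is not deconjugated through a vinylketene; no stereocentre is formed or touched.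

Step 2
Reactants: 3 (1R,2S,5R)-5-methyl-2-(2-phenylpropan-2-yl)cyclohexyl 3-methylbut-2-enoate; 4 2-(3-chloropropyl)-2-methyl-1,3-dioxolane
Product: 7 (1R,2S,5R)-5-methyl-2-(2-phenylpropan-2-yl)cyclohexyl 3,3-dimethyl-6-(2-methyl-1,3-dioxolan-2-yl)hexanoate, via Grignard reagent 5 (not isolated), via silyl ketene acetal 6 (not isolated)
Conditions: 4, Mg, THF, reflux; then 3, CuBr·SMe2 (10 mol%), Me3SiCl, DMPU, THF, –40 → 0 °C; aq NH4Cl/NH3
Reagents that add atoms: none
Why: Copper-catalysed conjugate addition of a Grignard reagent, accelerated by Me3SiCl, which is the standard way to force 1,4-addition onto β,β-disubstituted enoates; it creates the quaternary C1 (not stereogenic) while the dioxolane keeps the future C5 ketone masked.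

Step 3
Reactants: 7 (1R,2S,5R)-5-methyl-2-(2-phenylpropan-2-yl)cyclohexyl 3,3-dimethyl-6-(2-methyl-1,3-dioxolan-2-yl)hexanoate
Product: 9 (1R,2S,5R)-5-methyl-2-(2-phenylpropan-2-yl)cyclohexyl 2-chloro-3,3-dimethyl-6-(2-methyl-1,3-dioxolan-2-yl)hexanoate (both C2 epimers), via lithium enolate 8 (not isolated)
Conditions: LiN(i-Pr)2, THF, –78 °C; then N-chlorosuccinimide, –78 → 0 °C
Reagents that add atoms: N-chlorosuccinimide, O=C1CCC(=O)N1Cl
Why: α-Chlorination of an ester lithium enolate by an N-chloro imide; the only enolisable position is C6, the dioxolane is inert to the amide base, and the chlorine-bearing centre forms as both epimers, which is harmless because step 5 passes through the planar enolate.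

Step 4
Reactants: 9 (1R,2S,5R)-5-methyl-2-(2-phenylpropan-2-yl)cyclohexyl 2-chloro-3,3-dimethyl-6-(2-methyl-1,3-dioxolan-2-yl)hexanoate
Product: 10 (1R,2S,5R)-5-methyl-2-(2-phenylpropan-2-yl)cyclohexyl 2-chloro-3,3-dimethyl-7-oxooctanoate (both C2 epimers)
Conditions: 1 M HCl, THF, rt
Reagents that add atoms: water, O
Why: Acid-catalysed hydrolysis of a dioxolane (ketal cleavage); dilute acid at room temperature leaves the hindered ester and the neopentyl C–Cl bond alone.

Step 5
Reactants: 10 (1R,2S,5R)-5-methyl-2-(2-phenylpropan-2-yl)cyclohexyl 2-chloro-3,3-dimethyl-7-oxooctanoate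
Product: 13 (1R,2S,5R)-5-methyl-2-(2-phenylpropan-2-yl)cyclohexyl (1S,6R)-2,2,6-trimethyl-7-oxabicyclo[4.1.0]heptane-1-carboxylate [8-phenylmenthyl (5R,6S)-5,6-epoxy-β-cyclogeranate], via potassium chloro-enolate 11 (not isolated), via trans-chloro aldolate 12 (not isolated)
Conditions: t-BuOK (1.2 equiv), THF/t-BuOH, –40 → 0 °C, high dilution
Reagents that add atoms: none
Why: Proposed new method: tert-butoxide reversibly removes the single acidic hydrogen at C6 (C1 is quaternary), the chloro-enolate 11 adds to the C5 ketone through a chair-like 6-(enolexo)-exo-trig aldol closure of ring A, and aldolate 12, whose alkoxide stands anti to chlorine, expels chloride in a 3-exo-tet closure of the oxirane (a Darzens condensation run intramolecularly). The closest known reaction types are the auxiliary-controlled Darzens condensation of 8-phenylmenthyl chloroacetate with ketones under t-BuOK and intramolecular Darzens ring closures of halo carbonyl compounds; attack of an α-branched chloro-ester enolate on a tethered ketone to give a ring-fused tetrasubstituted oxirane has not been shown. C6 is set by the auxiliary, whose phenyl ring lies over one face of the enolate so that the ketone is engaged on the open face, and the chloride displacement then inverts C6. C5 is set by the ring constraint: only the aldolate with oxygen trans to chlorine can close and the oxirane can only be cis-fused, while the other aldolate returns by retro-aldol, so C5 follows C6. The step needs chemoselectivity for the chloro-enolate over the more easily formed ketone enolates and face selectivity at C6; the first is secured because t-BuOH keeps all enolisations reversible, the bulky secondary ester shuts off Dieckmann acylation and the neopentyl C–Cl carbon resists 5-exo alkylation, which leaves epoxide formation as the only irreversible exit, and the second by the auxiliary, with any minor diastereomer of 13 removed by chromatography.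

Step 6
Reactants: 13 (1R,2S,5R)-5-methyl-2-(2-phenylpropan-2-yl)cyclohexyl (1S,6R)-2,2,6-trimethyl-7-oxabicyclo[4.1.0]heptane-1-carboxylate
Product: 14 [(1R,6R)-2,2,6-trimethyl-7-oxabicyclo[4.1.0]heptan-1-yl]methanol
Conditions: LiAlH4, Et2O, 0 °C → rt; then H2O, aq NaOH
Reagents that add atoms: none
Why: LiAlH4 reduction of an ester to the primary alcohol; both oxirane carbons are fully substituted and therefore closed to hydride attack, C5 and C6 are not touched, and auxiliary 1 is recovered for reuse.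

Step 7
Reactants: 14 [(1R,6R)-2,2,6-trimethyl-7-oxabicyclo[4.1.0]heptan-1-yl]methanol
Product: 15 (1S,6R)-2,2,6-trimethyl-7-oxabicyclo[4.1.0]heptane-1-carbaldehyde
Conditions: n-Pr4N[RuO4] (5 mol%), N-methylmorpholine N-oxide, 4 Å molecular sieves, CH2Cl2, rt
Reagents that add atoms: none
Why: Ley–Griffith oxidation of a primary alcohol to the aldehyde under neutral, non-aqueous conditions that an acid-sensitive oxirane tolerates; 15 has no α-hydrogen and cannot epimerise.

Step 8
Reactants: 15 (1S,6R)-2,2,6-trimethyl-7-oxabicyclo[4.1.0]heptane-1-carbaldehyde; 16 diethyl [(2E)-3-cyano-2-methylprop-2-en-1-yl]phosphonate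
Product: 18 (2E,4E)-3-methyl-5-[(1S,6R)-2,2,6-trimethyl-7-oxabicyclo[4.1.0]heptan-1-yl]penta-2,4-dienenitrile, via phosphonate carbanion 17 (not isolated)
Conditions: NaH, THF, 0 °C; then 15, 0 °C → rt
Reagents that add atoms: none
Why: Horner–Wadsworth–Emmons olefination of a non-enolisable aldehyde with a nitrile-stabilised allylic phosphonate anion, which gives the E C7=C8 bond; the 9Z isomer that arises from the delocalised anion is removed by chromatography on base-washed silica.

Step 9
Reactants: 18 (2E,4E)-3-methyl-5-[(1S,6R)-2,2,6-trimethyl-7-oxabicyclo[4.1.0]heptan-1-yl]penta-2,4-dienenitrile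
Product: 20 (2E,4E)-3-methyl-5-[(1S,6R)-2,2,6-trimethyl-7-oxabicyclo[4.1.0]heptan-1-yl]penta-2,4-dienal, via N-aluminio aldimine 19 (not isolated)
Conditions: i-Bu2AlH, CH2Cl2, –78 °C; then aq potassium sodium tartrate, pH 7 buffer, 0 °C
Reagents that add atoms: water, O
Why: Partial reduction of a nitrile by i-Bu2AlH to the N-aluminio aldimine, hydrolysed to the aldehyde on buffered work-up; low temperature and the absence of acid protect the vinyl oxirane from furanoid rearrangement.

Step 10
Reactants: 21 (R)-α-ionone, (3E)-4-[(1R)-2,6,6-trimethylcyclohex-2-en-1-yl]but-3-en-2-one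
Product: 22 (1E)-3-methyl-1-[(1R)-2,6,6-trimethylcyclohex-2-en-1-yl]penta-1,4-dien-3-ol (both C3 epimers)
Conditions: CH2=CHMgBr, THF, –20 → 0 °C; aq NH4Cl
Reagents that add atoms: vinylmagnesium bromide, C=C[Mg]Br
Why: 1,2-Addition of a vinyl Grignard reagent to the ketone of an enone; C6′ is untouched, and the new carbinol centre forms as both epimers, which does not matter because it becomes sp2 in step 11.

Step 11
Reactants: 22 (1E)-3-methyl-1-[(1R)-2,6,6-trimethylcyclohex-2-en-1-yl]penta-1,4-dien-3-ol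
Product: 23 [(2E,4E)-3-methyl-5-[(1R)-2,6,6-trimethylcyclohex-2-en-1-yl]penta-2,4-dien-1-yl]triphenylphosphonium bromide
Conditions: Ph3P·HBr, MeOH, 0 °C → rt; crystallisation
Reagents that add atoms: triphenylphosphine hydrobromide, [Br-].[PH+](c1ccccc1)(c1ccccc1)c1ccccc1
Why: Acid-mediated allylic substitution with transposition (SN1′-type phosphonium salt formation), in which the tertiary bis-allylic alcohol ionises and PPh3 captures the cation at its primary terminus; C6′ is not part of the cation and is retained, and the E salt is purified by crystallisation.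

Step 12
Reactants: 23 [(2E,4E)-3-methyl-5-[(1R)-2,6,6-trimethylcyclohex-2-en-1-yl]penta-2,4-dien-1-yl]triphenylphosphonium bromide; 24 (2E,4E,6E)-2,7-dimethylocta-2,4,6-trienedial
Product: 26 (2E,4E,6E,8E,10E,12E)-2,7,11-trimethyl-13-[(1R)-2,6,6-trimethylcyclohex-2-en-1-yl]trideca-2,4,6,8,10,12-hexaenal, via C15 ylide 25 (not isolated)
Conditions: NaOMe, MeOH/CH2Cl2, 0 °C; 24 (3 equiv); then n-heptane, 80 °C; crystallisation
Reagents that add atoms: none
Why: Wittig olefination of a semi-stabilised allylic ylide with one aldehyde group of a symmetrical dialdehyde used in excess, so that mono-condensation dominates; the new C11′=C12′ bond is brought to E by brief heating before crystallisation, and C6′ is not affected by methoxide.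

Step 13
Reactants: 26 (2E,4E,6E,8E,10E,12E)-2,7,11-trimethyl-13-[(1R)-2,6,6-trimethylcyclohex-2-en-1-yl]trideca-2,4,6,8,10,12-hexaenal
Product: 27 (2E,4E,6E,8E,10E,12E)-2,7,11-trimethyl-13-[(1R)-2,6,6-trimethylcyclohex-2-en-1-yl]trideca-2,4,6,8,10,12-hexaen-1-ol
Conditions: NaBH4, EtOH/THF, 0 °C
Reagents that add atoms: none
Why: Borohydride 1,2-reduction of a conjugated aldehyde to the primary polyenyl alcohol; no other group in 26 is reducible under these conditions.

Step 14
Reactants: 27 (2E,4E,6E,8E,10E,12E)-2,7,11-trimethyl-13-[(1R)-2,6,6-trimethylcyclohex-2-en-1-yl]trideca-2,4,6,8,10,12-hexaen-1-ol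
Product: 28 [(2E,4E,6E,8E,10E,12E)-2,7,11-trimethyl-13-[(1R)-2,6,6-trimethylcyclohex-2-en-1-yl]trideca-2,4,6,8,10,12-hexaen-1-yl]triphenylphosphonium bromide
Conditions: Ph3P·HBr, MeOH/CH2Cl2, 0 °C → rt
Reagents that add atoms: triphenylphosphine hydrobromide, [Br-].[PH+](c1ccccc1)(c1ccccc1)c1ccccc1
Why: Phosphonium salt formation from a primary polyenylic alcohol with Ph3P·HBr (SN1-type substitution through the delocalised cation, captured at the primary terminus), as practised for retinyl-type salts; it is done on the epoxide-free half so that the oxirane never meets acid.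

Step 15
Reactants: 28 [(2E,4E,6E,8E,10E,12E)-2,7,11-trimethyl-13-[(1R)-2,6,6-trimethylcyclohex-2-en-1-yl]trideca-2,4,6,8,10,12-hexaen-1-yl]triphenylphosphonium bromide; 20 (2E,4E)-3-methyl-5-[(1S,6R)-2,2,6-trimethyl-7-oxabicyclo[4.1.0]heptan-1-yl]penta-2,4-dienal
Product: 30 (5R,6S,6′R)-5,6-epoxy-5,6-dihydro-β,ε-carotene (target), via C25 ylide 29 (not isolated)
Conditions: NaOMe, MeOH/CH2Cl2, 0 °C → rt; then n-heptane, reflux, dark, N2; crystallisation
Reagents that add atoms: none
Why: Wittig olefination joins the two halves at C11=C12; Z isomers of the new disubstituted bond should relax thermally to the all-E polyene, and the basic, acid-free conditions leave C5, C6 and C6′ unchanged.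

Compound list
1 | (–)-8-phenylmenthol, (1R,2S,5R)-5-methyl-2-(2-phenylpropan-2-yl)cyclohexan-1-ol | O[C@@H]1C[C@H](C)CC[C@H]1C(C)(C)c1ccccc1 | starting material
2 | 3-methylbut-2-enoyl chloride | CC(C)=CC(Cl)=O | starting material
3 | (1R,2S,5R)-5-methyl-2-(2-phenylpropan-2-yl)cyclohexyl 3-methylbut-2-enoate | CC(C)=CC(=O)O[C@@H]1C[C@H](C)CC[C@H]1C(C)(C)c1ccccc1 | intermediate
4 | 2-(3-chloropropyl)-2-methyl-1,3-dioxolane | CC1(CCCCl)OCCO1 | starting material
5 | [3-(2-methyl-1,3-dioxolan-2-yl)propyl]magnesium chloride (not isolated) | CC1(CCC[Mg]Cl)OCCO1 | intermediate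
6 | trimethylsilyl ketene acetal of 7 (not isolated) | CC1(CCCC(C)(C)C=C(O[Si](C)(C)C)O[C@@H]2C[C@H](C)CC[C@H]2C(C)(C)c2ccccc2)OCCO1 | intermediate
7 | (1R,2S,5R)-5-methyl-2-(2-phenylpropan-2-yl)cyclohexyl 3,3-dimethyl-6-(2-methyl-1,3-dioxolan-2-yl)hexanoate | CC1(CCCC(C)(C)CC(=O)O[C@@H]2C[C@H](C)CC[C@H]2C(C)(C)c2ccccc2)OCCO1 | intermediate
8 | lithium enolate of 7 (not isolated) | CC1(CCCC(C)(C)C=C(O[Li])O[C@@H]2C[C@H](C)CC[C@H]2C(C)(C)c2ccccc2)OCCO1 | intermediate
9 | (1R,2S,5R)-5-methyl-2-(2-phenylpropan-2-yl)cyclohexyl 2-chloro-3,3-dimethyl-6-(2-methyl-1,3-dioxolan-2-yl)hexanoate, both C2 epimers | CC1(CCCC(C)(C)C(Cl)C(=O)O[C@@H]2C[C@H](C)CC[C@H]2C(C)(C)c2ccccc2)OCCO1 | intermediate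
10 | (1R,2S,5R)-5-methyl-2-(2-phenylpropan-2-yl)cyclohexyl 2-chloro-3,3-dimethyl-7-oxooctanoate, both C2 epimers (key-step precursor) | CC(=O)CCCC(C)(C)C(Cl)C(=O)O[C@@H]1C[C@H](C)CC[C@H]1C(C)(C)c1ccccc1 | intermediate
11 | potassium chloro-enolate of 10 (not isolated) | CC(=O)CCCC(C)(C)C(Cl)=C(O[K])O[C@@H]1C[C@H](C)CC[C@H]1C(C)(C)c1ccccc1 | intermediate
12 | potassium alkoxide of 8-phenylmenthyl (1R,2R)-1-chloro-2-hydroxy-2,6,6-trimethylcyclohexane-1-carboxylate, O and Cl trans (not isolated) | O=C(O[C@@H]2C[C@H](C)CC[C@H]2C(C)(C)c2ccccc2)[C@]1(Cl)[C@](C)(O[K])CCCC1(C)C | intermediate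
13 | (1R,2S,5R)-5-methyl-2-(2-phenylpropan-2-yl)cyclohexyl (1S,6R)-2,2,6-trimethyl-7-oxabicyclo[4.1.0]heptane-1-carboxylate (key-step product) | O=C(O[C@@H]3C[C@H](C)CC[C@H]3C(C)(C)c3ccccc3)[C@@]12O[C@]1(C)CCCC2(C)C | intermediate
14 | [(1R,6R)-2,2,6-trimethyl-7-oxabicyclo[4.1.0]heptan-1-yl]methanol | OC[C@@]12O[C@]1(C)CCCC2(C)C | intermediate
15 | (1S,6R)-2,2,6-trimethyl-7-oxabicyclo[4.1.0]heptane-1-carbaldehyde | O=C[C@@]12O[C@]1(C)CCCC2(C)C | intermediate
16 | diethyl [(2E)-3-cyano-2-methylprop-2-en-1-yl]phosphonate | CCOP(=O)(OCC)C/C(C)=C/C#N | starting material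
17 | sodium salt of the carbanion of 16 (not isolated) | CCOP(=O)(OCC)[CH-]C(C)=CC#N.[Na+] | intermediate
18 | (2E,4E)-3-methyl-5-[(1S,6R)-2,2,6-trimethyl-7-oxabicyclo[4.1.0]heptan-1-yl]penta-2,4-dienenitrile | N#C/C=C(C)/C=C/[C@@]12O[C@]1(C)CCCC2(C)C | intermediate
19 | N-(diisobutylaluminio) aldimine of 20 (not isolated) | CC(C)C[Al](CC(C)C)N=C/C=C(C)/C=C/[C@@]12O[C@]1(C)CCCC2(C)C | intermediate
20 | (2E,4E)-3-methyl-5-[(1S,6R)-2,2,6-trimethyl-7-oxabicyclo[4.1.0]heptan-1-yl]penta-2,4-dienal | O=C/C=C(C)/C=C/[C@@]12O[C@]1(C)CCCC2(C)C | intermediate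
21 | (R)-α-ionone, (3E)-4-[(1R)-2,6,6-trimethylcyclohex-2-en-1-yl]but-3-en-2-one | CC1=CCCC(C)(C)[C@H]1/C=C/C(C)=O | starting material
22 | (1E)-3-methyl-1-[(1R)-2,6,6-trimethylcyclohex-2-en-1-yl]penta-1,4-dien-3-ol, both C3 epimers | CC1=CCCC(C)(C)[C@H]1/C=C/C(C)(O)C=C | intermediate
23 | [(2E,4E)-3-methyl-5-[(1R)-2,6,6-trimethylcyclohex-2-en-1-yl]penta-2,4-dien-1-yl]triphenylphosphonium bromide | CC1=CCCC(C)(C)[C@H]1/C=C/C(C)=C/C[P+](c1ccccc1)(c1ccccc1)c1ccccc1.[Br-] | intermediate
24 | (2E,4E,6E)-2,7-dimethylocta-2,4,6-trienedial | O=C/C(C)=C/C=C/C=C(C)/C=O | starting material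
25 | ylide of 23 (not isolated) | CC1=CCCC(C)(C)[C@H]1/C=C/C(C)=C/C=P(c1ccccc1)(c1ccccc1)c1ccccc1 | intermediate
26 | (2E,4E,6E,8E,10E,12E)-2,7,11-trimethyl-13-[(1R)-2,6,6-trimethylcyclohex-2-en-1-yl]trideca-2,4,6,8,10,12-hexaenal | CC1=CCCC(C)(C)[C@H]1/C=C/C(C)=C/C=C/C(C)=C/C=C/C=C(C)/C=O | intermediate
27 | (2E,4E,6E,8E,10E,12E)-2,7,11-trimethyl-13-[(1R)-2,6,6-trimethylcyclohex-2-en-1-yl]trideca-2,4,6,8,10,12-hexaen-1-ol | CC1=CCCC(C)(C)[C@H]1/C=C/C(C)=C/C=C/C(C)=C/C=C/C=C(C)/CO | intermediate
28 | [(2E,4E,6E,8E,10E,12E)-2,7,11-trimethyl-13-[(1R)-2,6,6-trimethylcyclohex-2-en-1-yl]trideca-2,4,6,8,10,12-hexaen-1-yl]triphenylphosphonium bromide | CC1=CCCC(C)(C)[C@H]1/C=C/C(C)=C/C=C/C(C)=C/C=C/C=C(C)/C[P+](c1ccccc1)(c1ccccc1)c1ccccc1.[Br-] | intermediate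
29 | ylide of 28 (not isolated) | CC1=CCCC(C)(C)[C@H]1/C=C/C(C)=C/C=C/C(C)=C/C=C/C=C(C)/C=P(c1ccccc1)(c1ccccc1)c1ccccc1 | intermediate
30 | (5R,6S,6′R)-5,6-epoxy-5,6-dihydro-β,ε-carotene | CC1=CCCC(C)(C)[C@H]1/C=C/C(C)=C/C=C/C(C)=C/C=C/C=C(C)/C=C/C=C(C)/C=C/[C@@]12O[C@]1(C)CCCC2(C)C | target

Total step count: 15.
Longest linear sequence: 10 steps (steps 1–9 and 15); the ε branch (steps 10–14) joins in step 15.

Steps most likely to fail

Step 5. Ketone-enolate chemistry (self-condensation, 5-exo alkylation) may outrun the Darzens funnel, or the auxiliary may give weak or reversed face selection that chromatography cannot correct. The fallback uses known chemistry only, sets out from 10 and returns at 14. The C5–C6 bond is made by a samarium diiodide-mediated intramolecular Reformatsky reaction of 10 (SmI2, THF, –78 °C), which should give (1R,2S,5R)-5-methyl-2-(2-phenylpropan-2-yl)cyclohexyl 2-hydroxy-2,6,6-trimethylcyclohexane-1-carboxylate F1. Dehydration (SOCl2, pyridine; the conjugated isomer separated from its double-bond isomers) gives (1R,2S,5R)-5-methyl-2-(2-phenylpropan-2-yl)cyclohexyl 2,6,6-trimethylcyclohex-1-ene-1-carboxylate F2. LiAlH4 reduction releases the auxiliary and gives β-cyclogeraniol, (2,6,6-trimethylcyclohex-1-en-1-yl)methanol F3. Sharpless asymmetric epoxidation of F3 (Ti(Oi-Pr)4, D-(–)-diethyl tartrate, t-BuOOH, 4 Å molecular sieves, CH2Cl2, –20 °C) then delivers oxygen to the face that gives 14, so that both stereocentres are set by the tartrate ligand.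

Step 2. The 1,4-addition may stall on the β,β-disubstituted enoate that carries the bulky ester, so that 1,2-addition or Grignard homocoupling takes over. The fallback sets out from 4 and returns at 7. Grignard reagent 5 from 4 is added with CuBr·SMe2 to diethyl isopropylidenemalonate, a much stronger acceptor, to give diethyl 2-[2-methyl-5-(2-methyl-1,3-dioxolan-2-yl)pentan-2-yl]propanedioate F4. Krapcho dealkoxycarbonylation (LiCl, wet DMSO, 150 °C) gives ethyl 3,3-dimethyl-6-(2-methyl-1,3-dioxolan-2-yl)hexanoate F5. Saponification (KOH, EtOH/H2O, acidified only to pH 5 to spare the dioxolane) gives 3,3-dimethyl-6-(2-methyl-1,3-dioxolan-2-yl)hexanoic acid F6. Steglich esterification of F6 with 1 (N,N′-dicyclohexylcarbodiimide, 4-(dimethylamino)pyridine, CH2Cl2) gives 7.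

Step 8. Addition of the C5 phosphonate anion to the neopentyl-type aldehyde may be slow, with erosion of the 9E geometry through the delocalised anion. The fallback sets out from 15 and returns at 18, and builds the chain one double bond at a time. Horner–Wadsworth–Emmons reaction of 15 with the small diethyl (2-oxopropyl)phosphonate (NaH, THF) gives the epoxy ionone (3E)-4-[(1S,6R)-2,2,6-trimethyl-7-oxabicyclo[4.1.0]heptan-1-yl]but-3-en-2-one F7. A second Horner–Wadsworth–Emmons reaction of F7 with diethyl (cyanomethyl)phosphonate (NaH, THF) gives 18 after removal of the 9Z isomer.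

Further compounds
F1 | step 5 | (1R,2S,5R)-5-methyl-2-(2-phenylpropan-2-yl)cyclohexyl 2-hydroxy-2,6,6-trimethylcyclohexane-1-carboxylate (diastereomer mixture) | CC1(O)CCCC(C)(C)C1C(=O)O[C@@H]1C[C@H](C)CC[C@H]1C(C)(C)c1ccccc1
F2 | step 5 | (1R,2S,5R)-5-methyl-2-(2-phenylpropan-2-yl)cyclohexyl 2,6,6-trimethylcyclohex-1-ene-1-carboxylate | CC1=C(C(=O)O[C@@H]2C[C@H](C)CC[C@H]2C(C)(C)c2ccccc2)C(C)(C)CCC1
F3 | step 5 | β-cyclogeraniol, (2,6,6-trimethylcyclohex-1-en-1-yl)methanol | CC1=C(CO)C(C)(C)CCC1
F4 | step 2 | diethyl 2-[2-methyl-5-(2-methyl-1,3-dioxolan-2-yl)pentan-2-yl]propanedioate | CCOC(=O)C(C(=O)OCC)C(C)(C)CCCC1(C)OCCO1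
F5 | step 2 | ethyl 3,3-dimethyl-6-(2-methyl-1,3-dioxolan-2-yl)hexanoate | CCOC(=O)CC(C)(C)CCCC1(C)OCCO1
F6 | step 2 | 3,3-dimethyl-6-(2-methyl-1,3-dioxolan-2-yl)hexanoic acid | OC(=O)CC(C)(C)CCCC1(C)OCCO1
F7 | step 8 | (3E)-4-[(1S,6R)-2,2,6-trimethyl-7-oxabicyclo[4.1.0]heptan-1-yl]but-3-en-2-one | CC(=O)/C=C/[C@@]12O[C@]1(C)CCCC2(C)C
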